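## Retrosynthetic overview

1. The target comes from a (2Z)-enoate by ester reduction, C19–O acetylation and C1–O desilylation; the C6=C7 bond is made by a Still–Gennari olefination of a geraniol-derived C1–C6 aldehyde with an α-alkyl phosphonoacetate that carries the ring.
2. The phosphonate is cut at C8–C9: conjugate addition of the 9-BBN adduct of a vinyl-substituted oxolanol to an α-phosphonoacrylate (C7 and C19 from the phosphonoacetate, C8 from formaldehyde).
3. Key step and only ring formation: the oxolane is closed by a C–O bond (oxygen on C12 to C15) through Shi epoxidation of the prenyl alkene and 5-endo epoxide opening at the tertiary carbon, which also installs the C14 hydroxyl.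
4. The open-chain anti pair (C11 methyl, C12 hydroxyl) comes from an iridium-catalysed anti-crotylation of 4-methylpent-3-en-1-ol.
5. Order: stereodiad, ring, chain extension, olefination, then adjustment of the two primary oxygens.

Assumption: carbon labels follow geranylgeraniol numbering of the target (C1 = CH2OH carbon, C19 = acetoxymethyl carbon on C7, C18 = methyl on C11, ring oxygen between C12 and C15, hydroxyl on C14).
Assumption: 1, 2, 7, 8 and 13 are bought; 12 is carried as a mixture of epimers at its phosphorus-bearing carbon, which becomes sp2 in step 7.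

## Route

Step 1  
Reactants: 1 4-methylpent-3-en-1-ol; 2 but-3-en-2-yl acetate (racemic)  
Product: 4 (3R,4S)-3,7-dimethylocta-1,6-dien-4-ol, via aldehyde 3 (not isolated)  
Conditions: 2 (2 equiv), [Ir(cod)Cl]2 (2.5 mol%), (R)-SEGPHOS (5 mol%), 4-cyano-3-nitrobenzoic acid (10 mol%), Cs2CO3 (20 mol%), THF, 90 °C, sealed tube  
Reagents that add atoms: none  
Why: Iridium-catalysed transfer-hydrogenative carbonyl crotylation (Krische type): the catalyst dehydrogenates 1 to aldehyde 3 and adds the (E)-σ-crotyl iridium species to it through a closed chair transition state, which makes methyl and hydroxyl anti and, with the (R)-ligand directing attack on the Re face, gives the (3R,4S) isomer while the trisubstituted alkene is left alone.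

Step 2  
Reactants: 4 (3R,4S)-3,7-dimethylocta-1,6-dien-4-ol  
Product: 6 (3R,5S)-5-[(2R)-but-3-en-2-yl]-2,2-dimethyloxolan-3-ol, via epoxy alcohol 5 (not isolated)  
Conditions: Shi ketone (1,2:4,5-di-O-isopropylidene-β-D-erythro-2,3-hexodiulo-2,6-pyranose, 30 mol%), KHSO5 (as 2KHSO5·KHSO4·K2SO4), K2CO3, Bu4NHSO4 (cat.), MeCN–(MeO)2CH2 / aq. Na2B4O7–Na2EDTA buffer (pH 10.5), 0 °C; then (±)-camphor-10-sulfonic acid (10 mol%), CH2Cl2, 0 °C → rt  
Reagents that add atoms: potassium peroxymonosulfate, `[K+].[O-]S(=O)(=O)OO`  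
Why: Shi asymmetric epoxidation (dioxirane oxygen transfer) acts only on the electron-rich trisubstituted alkene and sets the (R) epoxide carbon under catalyst control, and acid then drives a 5-endo epoxide-opening cycloetherification in which the existing hydroxyl attacks the tertiary epoxide carbon, so the ring C–O bond forms with both carbinol configurations retained (C3 R, C5 S, substituents trans).

Step 3  
Reactants: 7 methyl 2-[bis(2,2,2-trifluoroethoxy)phosphoryl]acetate; 8 paraformaldehyde  
Product: 10 methyl 2-[bis(2,2,2-trifluoroethoxy)phosphoryl]prop-2-enoate, via ether adduct 9 (not isolated)  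
Conditions: (CH2O)n (1.5 equiv), piperidine (10 mol%), CF3CH2OH, 70 °C; then TsOH·H2O (5 mol%), toluene, reflux with removal of CF3CH2OH; used fresh (BHT)  
Reagents that add atoms: none  
Why: Knoevenagel condensation of the doubly activated methylene with formaldehyde, run in trifluoroethanol so that no foreign alkoxide can exchange at phosphorus and the reactive acrylate is stored as ether adduct 9 until acid-catalysed β-elimination releases it.

Step 4  
Reactants: 6 (3R,5S)-5-[(2R)-but-3-en-2-yl]-2,2-dimethyloxolan-3-ol; 10 methyl 2-[bis(2,2,2-trifluoroethoxy)phosphoryl]prop-2-enoate  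
Product: 12 methyl (6R)-2-[bis(2,2,2-trifluoroethoxy)phosphoryl]-6-[(2S,4R)-4-hydroxy-5,5-dimethyloxolan-2-yl]heptanoate, via alkylborane 11 (not isolated)  
Conditions: 9-BBN-H (2.2 equiv), THF, 0 °C → rt; then CuCl (10 mol%), 1,3-bis(2,4,6-trimethylphenyl)imidazolium chloride (10 mol%), KOPh (25 mol%), 10 (1.3 equiv, slow addition), THF, 0 °C → rt; aq. NH4Cl  
Reagents that add atoms: none  
Why: Proposed new method: anti-Markovnikov hydroboration with 9-BBN places boron on the terminal carbon (and O-borylates the hydroxyl), phenoxide turns the B-alkyl group into a borate that transmetalates to a monovalent copper–carbene centre, the resulting alkylcopper adds 1,4 to the unsubstituted terminus of the doubly activated acrylate and the stabilised enolate returns to boron to close the cycle, which joins the ring fragment to the olefination handle in one operation; the closest known reaction type is the copper-catalysed conjugate addition of B-alkyl-9-BBN reagents to alkylidene cyanoacetates and acyl-imidazole enones, not yet shown for α-phosphonoacrylates, and the new phosphorus-bearing carbon is an epimer mixture that is erased in step 7.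

Step 5  
Reactants: 13 geraniol  
Product: 14 tert-butyl{[(2E)-3,7-dimethylocta-2,6-dien-1-yl]oxy}dimethylsilane  
Conditions: TBSCl (1.1 equiv), imidazole (2 equiv), CH2Cl2, 0 °C → rt  
Reagents that add atoms: tert-butyldimethylsilyl chloride (TBSCl), `CC(C)(C)[Si](C)(C)Cl`  
Why: Standard silylation of a primary allylic alcohol (imidazole-activated silyl transfer) masks C1–OH for the basic and hydridic steps that follow.

Step 6  
Reactants: 14 tert-butyl{[(2E)-3,7-dimethylocta-2,6-dien-1-yl]oxy}dimethylsilane  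
Product: 16 (4E)-6-[(tert-butyldimethylsilyl)oxy]-4-methylhex-4-enal, via ozonide 15 (not isolated)  
Conditions: O3 (1 equiv, Sudan Red 7B end point), CH2Cl2, −78 °C; then Me2S, −78 °C → rt  
Reagents that add atoms: ozone, `[O-][O+]=O`  
Why: Site-selective ozonolysis (Criegee mechanism) with one equivalent of ozone cleaves the remote trisubstituted alkene, which is more electron-rich than the alkene deactivated by the allylic silyloxy group, and dimethyl sulfide reduces the ozonide to the aldehyde.

Step 7  
Reactants: 12 methyl (6R)-2-[bis(2,2,2-trifluoroethoxy)phosphoryl]-6-[(2S,4R)-4-hydroxy-5,5-dimethyloxolan-2-yl]heptanoate; 16 (4E)-6-[(tert-butyldimethylsilyl)oxy]-4-methylhex-4-enal  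
Product: 17 methyl (2Z,6E)-8-[(tert-butyldimethylsilyl)oxy]-2-{(4R)-4-[(2S,4R)-4-hydroxy-5,5-dimethyloxolan-2-yl]pentyl}-6-methylocta-2,6-dienoate  
Conditions: 12, KN(SiMe3)2 (1.05 equiv), 18-crown-6 (3 equiv), THF, −78 °C; then 16, −78 °C  
Reagents that add atoms: none  
Why: Still–Gennari variant of the Horner–Wadsworth–Emmons olefination: the electron-poor bis(trifluoroethyl) phosphonate anion with a crown-ether-separated potassium ion adds and eliminates under kinetic control, which places the ester cis to the aldehyde-derived chain (2Z), and the minor 2E isomer is removed by chromatography.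

Step 8  
Reactants: 17 methyl (2Z,6E)-8-[(tert-butyldimethylsilyl)oxy]-2-{(4R)-4-[(2S,4R)-4-hydroxy-5,5-dimethyloxolan-2-yl]pentyl}-6-methylocta-2,6-dienoate  
Product: 18 (2Z,6E)-8-[(tert-butyldimethylsilyl)oxy]-2-{(4R)-4-[(2S,4R)-4-hydroxy-5,5-dimethyloxolan-2-yl]pentyl}-6-methylocta-2,6-dien-1-ol  
Conditions: i-Bu2AlH (3.5 equiv), CH2Cl2, −78 °C; aq. potassium sodium tartrate  
Reagents that add atoms: none  
Why: 1,2-Reduction of the conjugated ester with i-Bu2AlH at −78 °C gives the allylic alcohol without changing the alkene geometry, the silyl ether or the ring (the free hydroxyl only consumes one equivalent of hydride).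

Step 9  
Reactants: 18 (2Z,6E)-8-[(tert-butyldimethylsilyl)oxy]-2-{(4R)-4-[(2S,4R)-4-hydroxy-5,5-dimethyloxolan-2-yl]pentyl}-6-methylocta-2,6-dien-1-ol  
Product: 19 (2Z,6E)-8-[(tert-butyldimethylsilyl)oxy]-2-{(4R)-4-[(2S,4R)-4-hydroxy-5,5-dimethyloxolan-2-yl]pentyl}-6-methylocta-2,6-dien-1-yl acetate  
Conditions: Ac2O (1.15 equiv), pyridine, CH2Cl2, −20 → 0 °C  
Reagents that add atoms: acetic anhydride, `CC(=O)OC(C)=O`  
Why: Chemoselective acetylation (nucleophilic acyl substitution without DMAP at low temperature): the primary allylic alcohol reacts far faster than the secondary ring hydroxyl, which is shielded by the adjacent gem-dimethyl carbon.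

Step 10  
Reactants: 19 (2Z,6E)-8-[(tert-butyldimethylsilyl)oxy]-2-{(4R)-4-[(2S,4R)-4-hydroxy-5,5-dimethyloxolan-2-yl]pentyl}-6-methylocta-2,6-dien-1-yl acetate  
Product: 20 (2Z,6E)-8-hydroxy-2-{(4R)-4-[(2S,4R)-4-hydroxy-5,5-dimethyloxolan-2-yl]pentyl}-6-methylocta-2,6-dien-1-yl acetate  
Conditions: HF·pyridine, pyridine, THF, 0 °C → rt  
Reagents that add atoms: none  
Why: Fluoride-mediated desilylation with pyridine-buffered HF·pyridine removes the primary TBS ether and leaves the allylic acetate, both alkenes and the oxolane untouched.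

## Compound list

```
1 | 4-methylpent-3-en-1-ol | CC(C)=CCCO | starting material
2 | but-3-en-2-yl acetate (racemic) | CC(OC(C)=O)C=C | starting material
3 | 4-methylpent-3-enal | CC(C)=CCC=O | intermediate
4 | (3R,4S)-3,7-dimethylocta-1,6-dien-4-ol | C=C[C@@H](C)[C@@H](O)CC=C(C)C | intermediate
5 | (2S,3R)-1-[(2R)-3,3-dimethyloxiran-2-yl]-3-methylpent-4-en-2-ol | C=C[C@@H](C)[C@@H](O)C[C@@H]1C(C)(C)O1 | intermediate
6 | (3R,5S)-5-[(2R)-but-3-en-2-yl]-2,2-dimethyloxolan-3-ol | C=C[C@@H](C)[C@@H]1C[C@@H](O)C(C)(C)O1 | intermediate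
7 | methyl 2-[bis(2,2,2-trifluoroethoxy)phosphoryl]acetate | COC(=O)CP(=O)(OCC(F)(F)F)OCC(F)(F)F | starting material
8 | paraformaldehyde (formaldehyde) | C=O | starting material
9 | methyl 2-[bis(2,2,2-trifluoroethoxy)phosphoryl]-3-(2,2,2-trifluoroethoxy)propanoate | COC(=O)C(COCC(F)(F)F)P(=O)(OCC(F)(F)F)OCC(F)(F)F | intermediate
10 | methyl 2-[bis(2,2,2-trifluoroethoxy)phosphoryl]prop-2-enoate | C=C(C(=O)OC)P(=O)(OCC(F)(F)F)OCC(F)(F)F | intermediate
11 | 9-{(3R)-3-[(2S,4R)-4-(9-borabicyclo[3.3.1]nonan-9-yloxy)-5,5-dimethyloxolan-2-yl]butyl}-9-borabicyclo[3.3.1]nonane | C[C@H](CCB1C2CCCC1CCC2)[C@@H]1C[C@@H](OB2C3CCCC2CCC3)C(C)(C)O1 | intermediate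
12 | methyl (6R)-2-[bis(2,2,2-trifluoroethoxy)phosphoryl]-6-[(2S,4R)-4-hydroxy-5,5-dimethyloxolan-2-yl]heptanoate (C2 epimers) | COC(=O)C(CCC[C@@H](C)[C@@H]1C[C@@H](O)C(C)(C)O1)P(=O)(OCC(F)(F)F)OCC(F)(F)F | intermediate
13 | geraniol, (2E)-3,7-dimethylocta-2,6-dien-1-ol | CC(C)=CCC/C(C)=C/CO | starting material
14 | tert-butyl{[(2E)-3,7-dimethylocta-2,6-dien-1-yl]oxy}dimethylsilane | CC(C)=CCC/C(C)=C/CO[Si](C)(C)C(C)(C)C | intermediate
15 | 3-{(3E)-5-[(tert-butyldimethylsilyl)oxy]-3-methylpent-3-en-1-yl}-5,5-dimethyl-1,2,4-trioxolane | CC1(C)OOC(CC/C(C)=C/CO[Si](C)(C)C(C)(C)C)O1 | intermediate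
16 | (4E)-6-[(tert-butyldimethylsilyl)oxy]-4-methylhex-4-enal | O=CCC/C(C)=C/CO[Si](C)(C)C(C)(C)C | intermediate
17 | methyl (2Z,6E)-8-[(tert-butyldimethylsilyl)oxy]-2-{(4R)-4-[(2S,4R)-4-hydroxy-5,5-dimethyloxolan-2-yl]pentyl}-6-methylocta-2,6-dienoate | COC(=O)/C(=C\CC/C(C)=C/CO[Si](C)(C)C(C)(C)C)CCC[C@@H](C)[C@@H]1C[C@@H](O)C(C)(C)O1 | intermediate
18 | (2Z,6E)-8-[(tert-butyldimethylsilyl)oxy]-2-{(4R)-4-[(2S,4R)-4-hydroxy-5,5-dimethyloxolan-2-yl]pentyl}-6-methylocta-2,6-dien-1-ol | OC/C(=C\CC/C(C)=C/CO[Si](C)(C)C(C)(C)C)CCC[C@@H](C)[C@@H]1C[C@@H](O)C(C)(C)O1 | intermediate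
19 | (2Z,6E)-8-[(tert-butyldimethylsilyl)oxy]-2-{(4R)-4-[(2S,4R)-4-hydroxy-5,5-dimethyloxolan-2-yl]pentyl}-6-methylocta-2,6-dien-1-yl acetate | CC(=O)OC/C(=C\CC/C(C)=C/CO[Si](C)(C)C(C)(C)C)CCC[C@@H](C)[C@@H]1C[C@@H](O)C(C)(C)O1 | intermediate
20 | (2Z,6E)-8-hydroxy-2-{(4R)-4-[(2S,4R)-4-hydroxy-5,5-dimethyloxolan-2-yl]pentyl}-6-methylocta-2,6-dien-1-yl acetate | CC(=O)OC/C(=C\CC/C(C)=C/CO)CCC[C@@H](C)[C@@H]1C[C@@H](O)C(C)(C)O1 | target
```

## Step count and risks

Total step count: 10. Longest linear sequence: 7 steps (steps 1, 2, 4, 7, 8, 9, 10, starting from 1 and 2).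

The three steps most likely to fail:

First, step 4, the proposed new step. The boron-to-copper transfer may be slow with the O-borylated substrate, and the product enolate may add to a second molecule of 10. The fallback uses only known reaction types (enolate alkylation, olefin cross-metathesis, catalytic hydrogenation); it sets out from 6 and 7 and comes back at 12. Phosphonoacetate 7 is C-allylated (NaH, allyl bromide, THF, 0 °C) to methyl 2-[bis(2,2,2-trifluoroethoxy)phosphoryl]pent-4-enoate F1. Cross-metathesis of 6 with an excess of F1 (second-generation Hoveyda–Grubbs catalyst, CH2Cl2, 40 °C) gives methyl (4E,6R)-2-[bis(2,2,2-trifluoroethoxy)phosphoryl]-6-[(2S,4R)-4-hydroxy-5,5-dimethyloxolan-2-yl]hept-4-enoate F2. Hydrogenation of its only alkene (H2, Pd/C, EtOAc) gives 12. This path costs one more step and makes acrylate 10 unnecessary.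

Second, step 3. Acrylate 10 is a strong Michael acceptor and may oligomerise, and its phosphonate esters may exchange during the hot, amine-catalysed condensation. The fallback replaces the Knoevenagel condensation by a Mannich–quaternisation–elimination sequence at or below room temperature; it sets out from 7 and comes back at 10. Compound 7 reacts with N,N-dimethylmethyleneiminium iodide and Et3N in CH2Cl2 to give methyl 2-[bis(2,2,2-trifluoroethoxy)phosphoryl]-3-(dimethylamino)propanoate F3. Methylation with MeI gives [2-[bis(2,2,2-trifluoroethoxy)phosphoryl]-3-methoxy-3-oxopropyl]trimethylammonium iodide F4. Brief shaking of F4 with aqueous NaHCO3 and CH2Cl2 at 0 °C eliminates trimethylamine and returns 10.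

Third, step 1. The transient β,γ-unsaturated aldehyde 3 may slip into conjugation under the basic, hot conditions before it is crotylated. The fallback separates oxidation from C–C bond formation and uses a stoichiometric chiral crotylborane at low temperature; it sets out from 1 and comes back at 4. Alcohol 1 is oxidised with Dess–Martin periodinane (NaHCO3, CH2Cl2, 0 °C) to aldehyde 3, which is used at once as a cold solution. Brown crotylboration follows, with the (E)-crotyl reagent made from trans-but-2-ene, KOt-Bu, n-BuLi and (+)-B-methoxydiisopinocampheylborane, then BF3·OEt2 and 3 at −78 °C, and oxidative work-up (NaOH, H2O2) gives 4. This fallback makes no compound outside the compound list (F0).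

## Further compounds

```
F1 | step 4 | methyl 2-[bis(2,2,2-trifluoroethoxy)phosphoryl]pent-4-enoate | COC(=O)C(CC=C)P(=O)(OCC(F)(F)F)OCC(F)(F)F
F2 | step 4 | methyl (4E,6R)-2-[bis(2,2,2-trifluoroethoxy)phosphoryl]-6-[(2S,4R)-4-hydroxy-5,5-dimethyloxolan-2-yl]hept-4-enoate | COC(=O)C(C/C=C/[C@@H](C)[C@@H]1C[C@@H](O)C(C)(C)O1)P(=O)(OCC(F)(F)F)OCC(F)(F)F
F3 | step 3 | methyl 2-[bis(2,2,2-trifluoroethoxy)phosphoryl]-3-(dimethylamino)propanoate | COC(=O)C(CN(C)C)P(=O)(OCC(F)(F)F)OCC(F)(F)F
F4 | step 3 | [2-[bis(2,2,2-trifluoroethoxy)phosphoryl]-3-methoxy-3-oxopropyl]trimethylammonium iodide | COC(=O)C(C[N+](C)(C)C)P(=O)(OCC(F)(F)F)OCC(F)(F)F.[I-]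
F0 | step 1 | none | none
```
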